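Ring C is disconnected at C4a–C4 and C8a–O1. These two bonds sit on neighbouring carbons of the fully substituted ring A, wedged between the C5 oxygen and the C8 benzyl arm, so both are formed in one operation. The ring A aryne (C4a≡C8a) is released by fluoride from an ortho-silyl aryl triflate that already carries the C7 methoxy group, both benzyl-protected 2-hydroxybenzyl arms and a C5 benzyl ether. It inserts into the carboxyl C–O bond of an O-silylated (R)-3-hydroxy-3-phenylpropanoic acid. The ortho-hydroxyaryl ketone so obtained is closed to ring C by Mitsunobu inversion, which fixes the 2S centre, and is then debenzylated.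

Key step: step 9

Assumption: the target is the 2S enantiomer and atoms carry flavanone numbering (O1, C2–C4, C4a, C5–C8, C8a); the carbinol of the acid is carried as a triisopropylsilyl ether because it has to outlast hot CsF.

Step 1
Reactants: 1 5-methoxyresorcinol
Product: 2 1-methoxy-3,5-bis(methoxymethoxy)benzene
Conditions: MOMCl (2.5 equiv), i-Pr2NEt, CH2Cl2, 0 °C to rt
Reagents that add atoms: chloromethyl methyl ether, COCCl
Why: Double O-alkylation of the phenols by the reactive α-chloro ether under amine base (Williamson-type ether synthesis) should be clean, and the two MOM ethers later steer lithiation to the carbon between them.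

Step 2
Reactants: 2 1-methoxy-3,5-bis(methoxymethoxy)benzene
Product: 4 2-bromo-5-methoxy-1,3-bis(methoxymethoxy)benzene, via aryllithium 3 (not isolated)
Conditions: n-BuLi (1.1 equiv), THF, 0 °C; then BrCCl2CCl2Br, −78 °C to rt
Reagents that add atoms: 1,2-dibromo-1,1,2,2-tetrachloroethane, BrC(Cl)(Cl)C(Cl)(Cl)Br
Why: Directed ortho-metalation should take place at the carbon flanked by the two chelating MOM ethers, and the aryllithium is brominated by halogen transfer; the bromine blocks the future C4a during the next step and later becomes the silicon site.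

Step 3
Reactants: 4 2-bromo-5-methoxy-1,3-bis(methoxymethoxy)benzene
Product: 5 1-bromo-3,5-diiodo-4-methoxy-2,6-bis(methoxymethoxy)benzene
Conditions: NIS (2.3 equiv), TFA (10 mol%), MeCN, 0 °C to rt, dark
Reagents that add atoms: N-iodosuccinimide, O=C1CCC(=O)N1I
Why: Electrophilic aromatic iodination should go to completion because the only two ring C–H positions left are each ortho or para to three oxygen substituents, while the bromine occupies the third activated carbon.

Step 4
Reactants: 5 1-bromo-3,5-diiodo-4-methoxy-2,6-bis(methoxymethoxy)benzene; 6 2-(benzyloxy)benzyl bromide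
Product: 8 1-bromo-4-methoxy-2,6-bis(methoxymethoxy)-3,5-bis[2-(benzyloxy)benzyl]benzene, via benzylzinc bromide 7 (not isolated)
Conditions: 6 (3 equiv), Zn dust, LiCl, THF, 0 °C to rt; then 5, Pd(PPh3)4 (5 mol%), THF, 50 °C
Reagents that add atoms: none
Why: In this Negishi cross-coupling zerovalent palladium inserts into the two C–I bonds far faster than into the C–Br bond shielded by two MOM ethers, so both arms are delivered in one operation by a neutral organozinc reagent and no strong base meets the benzyl ethers or the new diarylmethane CH2 groups.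

Step 5
Reactants: 8 1-bromo-4-methoxy-2,6-bis(methoxymethoxy)-3,5-bis[2-(benzyloxy)benzyl]benzene
Product: 9 2-bromo-5-methoxy-4,6-bis[2-(benzyloxy)benzyl]benzene-1,3-diol
Conditions: HCl (3 M), MeOH/THF, 40 °C
Reagents that add atoms: none
Why: Acid-catalysed acetal cleavage removes both MOM groups while the aryl benzyl ethers, the aryl bromide and the methyl ether are inert, and since no aryl–silicon bond is present yet, acid cannot cause protodesilylation.

Step 6
Reactants: 9 2-bromo-5-methoxy-4,6-bis[2-(benzyloxy)benzyl]benzene-1,3-diol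
Product: 13 3-hydroxy-5-methoxy-4,6-bis[2-(benzyloxy)benzyl]-2-(trimethylsilyl)phenyl trifluoromethanesulfonate, via bis(trimethylsilyl) ether 10 (not isolated), via lithium aryloxide 11 (not isolated), via silyloxy aryl triflate 12 (not isolated)
Conditions: HMDS, cat. TMSCl, THF, 65 °C, then evaporate; n-BuLi (1.1 equiv), THF, −78 °C; Tf2O (1.1 equiv), −78 to 0 °C; aq. citric acid/MeOH work-up
Reagents that add atoms: hexamethyldisilazane, C[Si](C)(C)N[Si](C)(C)C; trifluoromethanesulfonic anhydride, O=S(=O)(OS(=O)(=O)C(F)(F)F)C(F)(F)F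
Why: Bromine–lithium exchange followed by retro-Brook rearrangement (anionic 1,3 O→C silyl shift) moves exactly one silyl group to carbon, so only the phenoxide it leaves behind is triflated and the diol is desymmetrised without a statistical step; the remaining labile O–SiMe3 bond is hydrolysed in the mild acidic work-up.

Step 7
Reactants: 13 3-hydroxy-5-methoxy-4,6-bis[2-(benzyloxy)benzyl]-2-(trimethylsilyl)phenyl trifluoromethanesulfonate
Product: 14 3-(benzyloxy)-5-methoxy-4,6-bis[2-(benzyloxy)benzyl]-2-(trimethylsilyl)phenyl trifluoromethanesulfonate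
Conditions: BnOH (1.5 equiv), PPh3, DIAD, THF, 0 °C to rt
Reagents that add atoms: benzyl alcohol, OCc1ccccc1
Why: Mitsunobu etherification should benzylate the hindered phenol under neutral conditions, avoiding a metal phenoxide beside silicon that could shift the silyl group from carbon to oxygen and expel triflate prematurely.

Step 8
Reactants: 15 (R)-3-hydroxy-3-phenylpropanoic acid
Product: 17 (R)-3-phenyl-3-(triisopropylsilyloxy)propanoic acid, via bis-silylated acid 16 (not isolated)
Conditions: TIPSOTf (2.2 equiv), 2,6-lutidine, CH2Cl2, 0 °C to rt; then K2CO3, MeOH/THF/H2O, rt; acidify to pH 4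
Reagents that add atoms: triisopropylsilyl trifluoromethanesulfonate, CC(C)[Si](OS(=O)(=O)C(F)(F)F)(C(C)C)C(C)C
Why: Silylation of the hydroxyl and carboxyl groups followed by selective hydrolysis of the far more labile silyl ester should give the O-protected acid; the stereocentre takes no part and stays R.

Step 9
Reactants: 14 3-(benzyloxy)-5-methoxy-4,6-bis[2-(benzyloxy)benzyl]-2-(trimethylsilyl)phenyl trifluoromethanesulfonate; 17 (R)-3-phenyl-3-(triisopropylsilyloxy)propanoic acid
Product: 20 (R)-1-{6-(benzyloxy)-2-hydroxy-4-methoxy-3,5-bis[2-(benzyloxy)benzyl]phenyl}-3-phenyl-3-(triisopropylsilyloxy)propan-1-one, via cesium carboxylate 18 (not isolated), via ring A aryne 19 (not isolated)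
Conditions: 17 (2 equiv), Cs2CO3 (1 equiv), MeOH, rt, then evaporate and dry; 14, CsF (3 equiv), THF, 125 °C, sealed tube; aq. NH4Cl
Reagents that add atoms: none
Why: CsF strips the trimethylsilyl group from C4a of 14 with loss of triflate from C8a, generating aryne 19; the carboxylate oxygen of 18 adds to C8a, and the aryl anion thus placed on C4a attacks the adjacent ester carbonyl through a four-membered alkoxide that opens to the cesium salt of the ortho-hydroxyaryl ketone, so C8a–O1 and C4a–C4 form in one operation. This is the known insertion of arynes into the C–O bond of carboxylic acids (an intramolecular acyl transfer akin to an anionic Fries shift), run here on the dry cesium salt so that no acidic proton can quench the aryl anion to the O-aryl ester and no HF can strip the silyl ether. No ring is formed and no stereocentre is created; the carbinol centre of 17 is untouched and stays R. The selectivity needed is the orientation of addition: the C5 benzyloxy group withdraws electron density through the σ framework and distorts the aryne so that the nucleophile enters at the remote carbon C8a and the negative charge develops on C4a next to that oxygen, which should outweigh the steric bias of the C8 arm. The triisopropylsilyl ether keeps the secondary hydroxyl from adding to the aryne and resists CsF better than a smaller silyl group would.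

Step 10
Reactants: 20 (R)-1-{6-(benzyloxy)-2-hydroxy-4-methoxy-3,5-bis[2-(benzyloxy)benzyl]phenyl}-3-phenyl-3-(triisopropylsilyloxy)propan-1-one
Product: 21 (R)-1-{6-(benzyloxy)-2-hydroxy-4-methoxy-3,5-bis[2-(benzyloxy)benzyl]phenyl}-3-hydroxy-3-phenylpropan-1-one
Conditions: HF·pyridine, THF/pyridine, 0 °C to rt
Reagents that add atoms: none
Why: Fluoride-assisted Si–O cleavage under weakly acidic HF·pyridine should free the carbinol without the basic fluoride that would trigger E1cB dehydration or retro-aldol cleavage of the β-hydroxy ketone; the C–O bond at the stereocentre is not broken.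

Step 11
Reactants: 21 (R)-1-{6-(benzyloxy)-2-hydroxy-4-methoxy-3,5-bis[2-(benzyloxy)benzyl]phenyl}-3-hydroxy-3-phenylpropan-1-one
Product: 22 (2S)-5-(benzyloxy)-7-methoxy-6,8-bis[2-(benzyloxy)benzyl]-2-phenylchroman-4-one
Conditions: PPh3, DIAD, THF, 0 °C to rt
Reagents that add atoms: none
Why: In this intramolecular Mitsunobu etherification the C8a phenol, acidified by the ortho acyl group, displaces the oxyphosphonium-activated benzylic carbinol in an SN2 6-exo-tet closure, so the R carbinol should give the 2S flavanone by inversion.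

Step 12
Reactants: 22 (2S)-5-(benzyloxy)-7-methoxy-6,8-bis[2-(benzyloxy)benzyl]-2-phenylchroman-4-one
Product: 23 7-methoxydichamanetin
Conditions: H2 (1 atm), 10% Pd/C, EtOAc, rt, stopped at full debenzylation
Reagents that add atoms: none
Why: Catalytic hydrogenolysis cleaves the three aryl benzyl ethers much faster than the cyclic benzylic C2–O1 bond or the hydrogen-bonded aryl ketone, so with monitoring of hydrogen uptake ring C and the 2S centre should stay intact.

Compound list
1 | 5-methoxyresorcinol (5-methoxybenzene-1,3-diol) | COc1cc(O)cc(O)c1 | starting material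
2 | 1-methoxy-3,5-bis(methoxymethoxy)benzene | COCOc1cc(OC)cc(OCOC)c1 | intermediate
3 | [4-methoxy-2,6-bis(methoxymethoxy)phenyl]lithium | COCOc1cc(OC)cc(OCOC)c1[Li] | intermediate (not isolated)
4 | 2-bromo-5-methoxy-1,3-bis(methoxymethoxy)benzene | COCOc1cc(OC)cc(OCOC)c1Br | intermediate
5 | 1-bromo-3,5-diiodo-4-methoxy-2,6-bis(methoxymethoxy)benzene | COCOc1c(Br)c(OCOC)c(I)c(OC)c1I | intermediate
6 | 2-(benzyloxy)benzyl bromide | BrCc1ccccc1OCc1ccccc1 | starting material
7 | [2-(benzyloxy)benzyl]zinc bromide | Br[Zn]Cc1ccccc1OCc1ccccc1 | intermediate (not isolated)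
8 | 1-bromo-4-methoxy-2,6-bis(methoxymethoxy)-3,5-bis[2-(benzyloxy)benzyl]benzene | COCOc1c(Br)c(OCOC)c(Cc2ccccc2OCc2ccccc2)c(OC)c1Cc1ccccc1OCc1ccccc1 | intermediate
9 | 2-bromo-5-methoxy-4,6-bis[2-(benzyloxy)benzyl]benzene-1,3-diol | Oc1c(Br)c(O)c(Cc2ccccc2OCc2ccccc2)c(OC)c1Cc1ccccc1OCc1ccccc1 | intermediate
10 | bis(trimethylsilyl) ether of 9 | C[Si](C)(C)Oc1c(Br)c(O[Si](C)(C)C)c(Cc2ccccc2OCc2ccccc2)c(OC)c1Cc1ccccc1OCc1ccccc1 | intermediate (not isolated)
11 | lithium 5-methoxy-4,6-bis[2-(benzyloxy)benzyl]-2-(trimethylsilyl)-3-(trimethylsilyloxy)phenoxide | [Li]Oc1c([Si](C)(C)C)c(O[Si](C)(C)C)c(Cc2ccccc2OCc2ccccc2)c(OC)c1Cc1ccccc1OCc1ccccc1 | intermediate (not isolated)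
12 | 5-methoxy-4,6-bis[2-(benzyloxy)benzyl]-2-(trimethylsilyl)-3-(trimethylsilyloxy)phenyl trifluoromethanesulfonate | FC(F)(F)S(=O)(=O)Oc1c([Si](C)(C)C)c(O[Si](C)(C)C)c(Cc2ccccc2OCc2ccccc2)c(OC)c1Cc1ccccc1OCc1ccccc1 | intermediate (not isolated)
13 | 3-hydroxy-5-methoxy-4,6-bis[2-(benzyloxy)benzyl]-2-(trimethylsilyl)phenyl trifluoromethanesulfonate | FC(F)(F)S(=O)(=O)Oc1c([Si](C)(C)C)c(O)c(Cc2ccccc2OCc2ccccc2)c(OC)c1Cc1ccccc1OCc1ccccc1 | intermediate
14 | 3-(benzyloxy)-5-methoxy-4,6-bis[2-(benzyloxy)benzyl]-2-(trimethylsilyl)phenyl trifluoromethanesulfonate | COc1c(Cc2ccccc2OCc2ccccc2)c(OCc2ccccc2)c([Si](C)(C)C)c(OS(=O)(=O)C(F)(F)F)c1Cc1ccccc1OCc1ccccc1 | intermediate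
15 | (R)-3-hydroxy-3-phenylpropanoic acid | O[C@@H](c1ccccc1)CC(=O)O | starting material
16 | triisopropylsilyl (R)-3-phenyl-3-(triisopropylsilyloxy)propanoate | CC(C)[Si](C(C)C)(C(C)C)O[C@@H](c1ccccc1)CC(=O)O[Si](C(C)C)(C(C)C)C(C)C | intermediate (not isolated)
17 | (R)-3-phenyl-3-(triisopropylsilyloxy)propanoic acid | CC(C)[Si](C(C)C)(C(C)C)O[C@@H](c1ccccc1)CC(=O)O | intermediate
18 | cesium (R)-3-phenyl-3-(triisopropylsilyloxy)propanoate | CC(C)[Si](C(C)C)(C(C)C)O[C@@H](c1ccccc1)CC(=O)[O-].[Cs+] | intermediate (not isolated)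
19 | 3-(benzyloxy)-5-methoxy-4,6-bis[2-(benzyloxy)benzyl]benzyne (ring A aryne, C4a≡C8a) | COC1=C(Cc2ccccc2OCc2ccccc2)C#CC(OCc2ccccc2)=C1Cc1ccccc1OCc1ccccc1 | intermediate (not isolated)
20 | (R)-1-{6-(benzyloxy)-2-hydroxy-4-methoxy-3,5-bis[2-(benzyloxy)benzyl]phenyl}-3-phenyl-3-(triisopropylsilyloxy)propan-1-one | COc1c(Cc2ccccc2OCc2ccccc2)c(OCc2ccccc2)c(C(=O)C[C@@H](O[Si](C(C)C)(C(C)C)C(C)C)c2ccccc2)c(O)c1Cc1ccccc1OCc1ccccc1 | intermediate
21 | (R)-1-{6-(benzyloxy)-2-hydroxy-4-methoxy-3,5-bis[2-(benzyloxy)benzyl]phenyl}-3-hydroxy-3-phenylpropan-1-one | COc1c(Cc2ccccc2OCc2ccccc2)c(OCc2ccccc2)c(C(=O)C[C@@H](O)c2ccccc2)c(O)c1Cc1ccccc1OCc1ccccc1 | intermediate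
22 | (2S)-5-(benzyloxy)-7-methoxy-6,8-bis[2-(benzyloxy)benzyl]-2-phenylchroman-4-one | COc1c(Cc2ccccc2OCc2ccccc2)c(OCc2ccccc2)c2c(c1Cc1ccccc1OCc1ccccc1)O[C@H](c1ccccc1)CC2=O | intermediate
23 | 7-methoxydichamanetin, (2S)-5-hydroxy-6,8-bis(2-hydroxybenzyl)-7-methoxy-2-phenylchroman-4-one | COc1c(Cc2ccccc2O)c(O)c2c(c1Cc1ccccc1O)O[C@H](c1ccccc1)CC2=O | target

Total step count: 12. Longest linear sequence: 11 steps (steps 1–7 and 9–12, from 1); step 8 prepares the acid partner.

Steps most likely to fail

Step 9. The aryl anion on C4a may be protonated before acyl transfer, which would stop at the O-aryl ester. The carboxylate may add with the opposite orientation, or the ether oxygen of the C8 arm may capture the aryne. Fluoride may also remove the silyl ether, after which β-elimination and unselective oxa-Michael closure would erode the stereocentre. The fallback replaces the aryne insertion by acylation of an organolithium and sets out from 8. Acid 17 is converted with MeNHOMe·HCl and EDC into the Weinreb amide (R)-N-methoxy-N-methyl-3-phenyl-3-(triisopropylsilyloxy)propanamide F1. Bromide 8 undergoes bromine–lithium exchange (n-BuLi, THF, −78 °C) to [4-methoxy-2,6-bis(methoxymethoxy)-3,5-bis[2-(benzyloxy)benzyl]phenyl]lithium F2, which is acylated by F1 to give (R)-1-{4-methoxy-2,6-bis(methoxymethoxy)-3,5-bis[2-(benzyloxy)benzyl]phenyl}-3-phenyl-3-(triisopropylsilyloxy)propan-1-one F3. HCl in MeOH at room temperature removes the two MOM groups ortho to the carbonyl and should give (R)-1-{2,6-dihydroxy-4-methoxy-3,5-bis[2-(benzyloxy)benzyl]phenyl}-3-phenyl-3-(triisopropylsilyloxy)propan-1-one F4. One equivalent of BnBr with K2CO3 in acetone then benzylates one of the two equivalent phenols, the other being held in a hydrogen bond to the carbonyl, and the route is rejoined at 20.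

Step 7. Alkylation of the doubly ortho-substituted phenol may be slow, and a phenoxide beside silicon may shift the silyl group to oxygen and release the aryne early. The fallback installs the benzyl ether before the silyl triflate is built and sets out from 9. Monobenzylation of 9 (BnBr 1 equiv, K2CO3, acetone, unreacted 9 recycled) gives 3-(benzyloxy)-2-bromo-5-methoxy-4,6-bis[2-(benzyloxy)benzyl]phenol F5. HMDS converts it into [3-(benzyloxy)-2-bromo-5-methoxy-4,6-bis[2-(benzyloxy)benzyl]phenoxy]trimethylsilane F6. n-BuLi at −78 °C effects exchange and retro-Brook shift to lithium 3-(benzyloxy)-5-methoxy-4,6-bis[2-(benzyloxy)benzyl]-2-(trimethylsilyl)phenoxide F7, which Tf2O converts into 14. This order is statistical in the benzylation but never exposes a silyl triflate to a phenoxide.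

Step 11. The activated β-hydroxy ketone may eliminate to the chalcone, whose unselective oxa-Michael closure would lower the enantiomeric purity, and closure may be slowed by the C8 arm beside the phenol. The fallback sets C2 by catalytic asymmetric conjugate addition instead of chiral-pool inversion and sets out from 14. Under the conditions of step 9 with cesium acetate in place of 18, 14 should give 1-{6-(benzyloxy)-2-hydroxy-4-methoxy-3,5-bis[2-(benzyloxy)benzyl]phenyl}ethan-1-one F8. N,N-dimethylformamide dimethyl acetal (toluene, 100 °C) gives the enaminone (E)-1-{6-(benzyloxy)-2-hydroxy-4-methoxy-3,5-bis[2-(benzyloxy)benzyl]phenyl}-3-(dimethylamino)prop-2-en-1-one F9. Dilute HCl in CH2Cl2 closes it to 5-(benzyloxy)-7-methoxy-6,8-bis[2-(benzyloxy)benzyl]-4H-chromen-4-one F10. Enantioselective conjugate addition of phenylboronic acid (Pd(OCOCF3)2, the t-BuPyOx enantiomer that delivers the 2S product, NH4PF6, H2O, 1,2-dichloroethane, 60 °C) then gives 22.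

Further compounds
F1 | step 9 | (R)-N-methoxy-N-methyl-3-phenyl-3-(triisopropylsilyloxy)propanamide | CC(C)[Si](C(C)C)(C(C)C)O[C@@H](c1ccccc1)CC(=O)N(C)OC
F2 | step 9 | [4-methoxy-2,6-bis(methoxymethoxy)-3,5-bis[2-(benzyloxy)benzyl]phenyl]lithium | COc1c(Cc2ccccc2OCc2ccccc2)c(OCOC)c([Li])c(OCOC)c1Cc1ccccc1OCc1ccccc1
F3 | step 9 | (R)-1-{4-methoxy-2,6-bis(methoxymethoxy)-3,5-bis[2-(benzyloxy)benzyl]phenyl}-3-phenyl-3-(triisopropylsilyloxy)propan-1-one | COc1c(Cc2ccccc2OCc2ccccc2)c(OCOC)c(C(=O)C[C@@H](O[Si](C(C)C)(C(C)C)C(C)C)c2ccccc2)c(OCOC)c1Cc1ccccc1OCc1ccccc1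
F4 | step 9 | (R)-1-{2,6-dihydroxy-4-methoxy-3,5-bis[2-(benzyloxy)benzyl]phenyl}-3-phenyl-3-(triisopropylsilyloxy)propan-1-one | COc1c(Cc2ccccc2OCc2ccccc2)c(O)c(C(=O)C[C@@H](O[Si](C(C)C)(C(C)C)C(C)C)c2ccccc2)c(O)c1Cc1ccccc1OCc1ccccc1
F5 | step 7 | 3-(benzyloxy)-2-bromo-5-methoxy-4,6-bis[2-(benzyloxy)benzyl]phenol | COc1c(Cc2ccccc2OCc2ccccc2)c(OCc2ccccc2)c(Br)c(O)c1Cc1ccccc1OCc1ccccc1
F6 | step 7 | [3-(benzyloxy)-2-bromo-5-methoxy-4,6-bis[2-(benzyloxy)benzyl]phenoxy]trimethylsilane | COc1c(Cc2ccccc2OCc2ccccc2)c(OCc2ccccc2)c(Br)c(O[Si](C)(C)C)c1Cc1ccccc1OCc1ccccc1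
F7 | step 7 | lithium 3-(benzyloxy)-5-methoxy-4,6-bis[2-(benzyloxy)benzyl]-2-(trimethylsilyl)phenoxide | COc1c(Cc2ccccc2OCc2ccccc2)c(OCc2ccccc2)c([Si](C)(C)C)c(O[Li])c1Cc1ccccc1OCc1ccccc1
F8 | step 11 | 1-{6-(benzyloxy)-2-hydroxy-4-methoxy-3,5-bis[2-(benzyloxy)benzyl]phenyl}ethan-1-one | COc1c(Cc2ccccc2OCc2ccccc2)c(OCc2ccccc2)c(C(C)=O)c(O)c1Cc1ccccc1OCc1ccccc1
F9 | step 11 | (E)-1-{6-(benzyloxy)-2-hydroxy-4-methoxy-3,5-bis[2-(benzyloxy)benzyl]phenyl}-3-(dimethylamino)prop-2-en-1-one | COc1c(Cc2ccccc2OCc2ccccc2)c(OCc2ccccc2)c(C(=O)/C=C/N(C)C)c(O)c1Cc1ccccc1OCc1ccccc1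
F10 | step 11 | 5-(benzyloxy)-7-methoxy-6,8-bis[2-(benzyloxy)benzyl]-4H-chromen-4-one | COc1c(Cc2ccccc2OCc2ccccc2)c(OCc2ccccc2)c2c(c1Cc1ccccc1OCc1ccccc1)OC=CC2=O
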